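**Plan**
Retrosynthesis: the acrylic acid is traced back through a terminal alkyne to a C2 ester, the C4–H bond to a C4 silyloxy group, and the ring is then cut at C2–C3 and O1–C6 into ethyl glyoxylate and a 2-silyloxy-3-homofarnesyl butadiene; the diene is cut at the enone methyl group and at the bond between farnesyl C1 and the methallyl carbon.
Enabling feature: in the 3,6-dihydro-2H-pyran (O1, C2, C3, C4=C5, C6, chain on C5) the O1–C2 unit is an aldehyde C=O and C3–C4=C5–C6 is a diene; a temporary silyloxy group on C4 is needed because the alkyl chain alone would steer the aldehyde carbon to the wrong diene terminus.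
Forward: farnesyl bromide is joined to dilithiated methallyl alcohol, the allylic alcohol is taken to the methyl enone and its silyl dienol ether, the single ring is closed by the oxa-Diels–Alder reaction, the C4 oxygen is removed through the enol triflate, and the ester is built up to the 2-substituted acrylic acid.
Stereochemistry: the only stereocentre (C2, R) is set by the chiral bis(oxazoline)–Cu(OTf)2 catalyst in the cycloaddition; both E alkenes come unchanged from (2E,6E)-farnesyl bromide.

Key step: step 6

Remark on the chemistry: ethyl glyoxylate is assumed to be freshly depolymerised by distillation from its commercial toluene solution, and the (4R,4'R)-tert-butyl ligand is chosen from the square-planar chelate model; its mirror image would be used if the facial sense proved opposite.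

**Route**

Step 1
Reactants: 1 (2E,6E)-farnesyl bromide; 2 methallyl alcohol (2-methylprop-2-en-1-ol)
Product: 4 (5E,9E)-6,10,14-trimethyl-2-methylidenepentadeca-5,9,13-trien-1-ol, via dilithiated methallyl alcohol 3 (not isolated)
Conditions: 2, n-BuLi (2.2 equiv), TMEDA, Et2O, 0 °C → rt; then 1, THF, −78 °C → rt; then H2O
Reagents that add atoms: none
Why: Allylic lithiation of the lithium alkoxide gives a dianion that is alkylated at carbon by the primary allylic bromide in an SN2 reaction (dianion alkylation), which leaves both E alkenes of the farnesyl unit untouched.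

Step 2
Reactants: 4 (5E,9E)-6,10,14-trimethyl-2-methylidenepentadeca-5,9,13-trien-1-ol
Product: 5 (5E,9E)-6,10,14-trimethyl-2-methylidenepentadeca-5,9,13-trienal
Conditions: MnO2 (activated, excess), CH2Cl2, rt
Reagents that add atoms: none
Why: MnO2 oxidises a primary allylic alcohol selectively to the enal (allylic alcohol oxidation) and does not touch the isolated trisubstituted alkenes.

Step 3
Reactants: 5 (5E,9E)-6,10,14-trimethyl-2-methylidenepentadeca-5,9,13-trienal
Product: 6 (6E,10E)-7,11,15-trimethyl-3-methylidenehexadeca-6,10,14-trien-2-ol (racemic at the carbinol carbon)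
Conditions: MeMgBr, Et2O, −78 → 0 °C; then H2O
Reagents that add atoms: methylmagnesium bromide, C[Mg]Br
Why: Grignard 1,2-addition of the hard methyl nucleophile to the enal carbonyl is favoured over conjugate addition at low temperature, and the new carbinol centre is erased in the next step.

Step 4
Reactants: 6 (6E,10E)-7,11,15-trimethyl-3-methylidenehexadeca-6,10,14-trien-2-ol
Product: 7 (6E,10E)-7,11,15-trimethyl-3-methylidenehexadeca-6,10,14-trien-2-one
Conditions: Dess–Martin periodinane, CH2Cl2, 0 °C → rt
Reagents that add atoms: none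
Why: Dess–Martin oxidation converts the secondary allylic alcohol into the ketone under nearly neutral conditions that spare the sensitive α-methylene ketone and the polyene.

Step 5
Reactants: 7 (6E,10E)-7,11,15-trimethyl-3-methylidenehexadeca-6,10,14-trien-2-one
Product: 8 tert-butyl(dimethyl){[(6E,10E)-7,11,15-trimethyl-3-methylidenehexadeca-1,6,10,14-tetraen-2-yl]oxy}silane
Conditions: TBSOTf, Et3N, CH2Cl2, −78 → 0 °C
Reagents that add atoms: tert-butyldimethylsilyl trifluoromethanesulfonate, CC(C)(C)[Si](C)(C)OS(=O)(=O)C(F)(F)F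
Why: Soft enolisation with a silyl triflate and a tertiary amine (silyl enol ether formation) can only remove a methyl proton, since the other α-carbon is sp2, and so should give the cross-conjugated 2-silyloxy diene as a single regioisomer.

Step 6
Reactants: 8 tert-butyl(dimethyl){[(6E,10E)-7,11,15-trimethyl-3-methylidenehexadeca-1,6,10,14-tetraen-2-yl]oxy}silane; 9 ethyl glyoxylate
Product: 10 ethyl (2R)-4-{[tert-butyl(dimethyl)silyl]oxy}-5-[(3E,7E)-4,8,12-trimethyltrideca-3,7,11-trien-1-yl]-3,6-dihydro-2H-pyran-2-carboxylate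
Conditions: Cu(OTf)2 (10 mol %), 2,2'-(propane-2,2-diyl)bis[(4R)-4-tert-butyl-4,5-dihydro-1,3-oxazole] (11 mol %), 9 (1.05 equiv, slow addition), CH2Cl2, −78 → −40 °C; filtration through Et3N-deactivated silica
Reagents that add atoms: none
Why: The 1,2-dicarbonyl unit of 9 is held as a five-membered chelate on the divalent copper centre of the Cu(OTf)2–bis(oxazoline) complex, which activates the aldehyde so that the enol silane terminus of 8 (future C3) bonds to the aldehyde carbon (future C2) while the aldehyde oxygen bonds to the methylidene carbon (future C6) in a concerted but asynchronous oxa-Diels–Alder reaction. The closest known reaction type is the copper–bis(oxazoline)-catalysed enantioselective hetero-Diels–Alder reaction of glyoxylate esters with conjugated dienes. The one ring, the 3,6-dihydro-2H-pyran, closes by [4+2] cycloaddition, which in its stepwise limit is a Mukaiyama aldol addition followed by 6-endo closure of the copper alkoxide onto the silyloxyallyl cation. The new stereocentre C2 is controlled by the C2-symmetric ligand, whose tert-butyl groups shield one face of the square-planar chelate so that the diene should add to the Re face of the aldehyde and give the 2R configuration. The step needs regioselectivity, which the silyloxy group on C4 secures by making C3 the nucleophilic terminus and thereby placing the chain on C5, and chemoselectivity over a glyoxylate–ene reaction of the chain alkenes, which the much higher nucleophilicity of the enol silane, the single equivalent of aldehyde and the low temperature should secure; the bulky silyl group also slows the silyl transfer that would stop the reaction at an open-chain aldol.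

Step 7
Reactants: 10 ethyl (2R)-4-{[tert-butyl(dimethyl)silyl]oxy}-5-[(3E,7E)-4,8,12-trimethyltrideca-3,7,11-trien-1-yl]-3,6-dihydro-2H-pyran-2-carboxylate
Product: 12 ethyl (2R)-4-{[(trifluoromethyl)sulfonyl]oxy}-5-[(3E,7E)-4,8,12-trimethyltrideca-3,7,11-trien-1-yl]-3,6-dihydro-2H-pyran-2-carboxylate, via caesium enolate 11 (not isolated)
Conditions: CsF, PhNTf2, DME, 0 °C → rt
Reagents that add atoms: N-phenylbis(trifluoromethanesulfonimide), O=S(=O)(N(c1ccccc1)S(=O)(=O)C(F)(F)F)C(F)(F)F
Why: Fluoride cleaves the Si–O bond to release the enolate regiospecifically at C4=C5 and the triflimide traps it on oxygen (enol triflate formation from an enol silane), while β-elimination of the ring oxygen is disfavoured because the endocyclic C6–O1 bond cannot align with the enolate π system.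

Step 8
Reactants: 12 ethyl (2R)-4-{[(trifluoromethyl)sulfonyl]oxy}-5-[(3E,7E)-4,8,12-trimethyltrideca-3,7,11-trien-1-yl]-3,6-dihydro-2H-pyran-2-carboxylate
Product: 13 ethyl (2R)-5-[(3E,7E)-4,8,12-trimethyltrideca-3,7,11-trien-1-yl]-3,6-dihydro-2H-pyran-2-carboxylate
Conditions: Pd(OAc)2 (5 mol %), PPh3 (10 mol %), HCO2H, Et3N, DMF, 60 °C
Reagents that add atoms: none
Why: Zerovalent palladium formed in the flask inserts into the vinyl C–OTf bond and formate delivers hydride with loss of CO2 (palladium-catalysed formate reduction of an enol triflate), which replaces the triflate by hydrogen without moving the C4=C5 double bond or disturbing C2.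

Step 9
Reactants: 13 ethyl (2R)-5-[(3E,7E)-4,8,12-trimethyltrideca-3,7,11-trien-1-yl]-3,6-dihydro-2H-pyran-2-carboxylate
Product: 15 (2R)-2-ethynyl-5-[(3E,7E)-4,8,12-trimethyltrideca-3,7,11-trien-1-yl]-3,6-dihydro-2H-pyran, via aldehyde 14 (not isolated)
Conditions: i-Bu2AlH (1.1 equiv), CH2Cl2, −78 °C; then MeOH, K2CO3, dimethyl (1-diazo-2-oxopropyl)phosphonate, −78 °C → rt; aqueous work-up
Reagents that add atoms: dimethyl (1-diazo-2-oxopropyl)phosphonate, COP(=O)(OC)C(=[N+]=[N-])C(C)=O
Why: The chelated tetrahedral aluminium adduct of the α-alkoxy ester holds the reduction at the aldehyde oxidation level, and the aldehyde released by methanol is homologated at once by the Ohira–Bestmann variant of the Seyferth–Gilbert reaction, so the epimerisable α-alkoxy aldehyde is never isolated.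

Step 10
Reactants: 15 (2R)-2-ethynyl-5-[(3E,7E)-4,8,12-trimethyltrideca-3,7,11-trien-1-yl]-3,6-dihydro-2H-pyran
Product: 16 methyl 2-{(2R)-5-[(3E,7E)-4,8,12-trimethyltrideca-3,7,11-trien-1-yl]-3,6-dihydro-2H-pyran-2-yl}prop-2-enoate
Conditions: Pd(OAc)2 (2 mol %), 2-(diphenylphosphino)pyridine (in slight excess over the acid), MsOH (cat.), CO (1 atm), MeOH/THF, 45 °C
Reagents that add atoms: carbon monoxide, [C-]#[O+]; methanol, CO
Why: A cationic complex of divalent palladium with the P,N ligand adds H and CO2Me across the terminal alkyne with Markovnikov selectivity (palladium-catalysed alkoxycarbonylation of a 1-alkyne), which places the ester on the internal carbon and gives the 1,1-disubstituted acrylate while the trisubstituted alkenes stay inert.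

Step 11
Reactants: 16 methyl 2-{(2R)-5-[(3E,7E)-4,8,12-trimethyltrideca-3,7,11-trien-1-yl]-3,6-dihydro-2H-pyran-2-yl}prop-2-enoate
Product: 17 2-{(2R)-5-[(3E,7E)-4,8,12-trimethyltrideca-3,7,11-trien-1-yl]-3,6-dihydro-2H-pyran-2-yl}prop-2-enoic acid
Conditions: LiOH, THF/MeOH/H2O, 0 °C → rt; then 1 M HCl to pH 3, 0 °C
Reagents that add atoms: lithium hydroxide (its hydroxide oxygen becomes the acid OH), [Li+].[OH-]
Why: Saponification of the methyl ester (ester hydrolysis) should be faster than conjugate addition to the α-substituted acrylate, and C2, which is not α to the carbonyl group, keeps its configuration.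

**Compound list**

1 | (2E,6E)-farnesyl bromide | BrC/C=C(\C)CC/C=C(\C)CCC=C(C)C | starting material
2 | methallyl alcohol (2-methylprop-2-en-1-ol) | C=C(C)CO | starting material
3 | dilithiated methallyl alcohol (lithium 2-(lithiomethyl)prop-2-en-1-olate) | [Li]CC(=C)CO[Li] | intermediate (not isolated)
4 | (5E,9E)-6,10,14-trimethyl-2-methylidenepentadeca-5,9,13-trien-1-ol | C=C(CO)CC/C=C(\C)CC/C=C(\C)CCC=C(C)C | intermediate
5 | (5E,9E)-6,10,14-trimethyl-2-methylidenepentadeca-5,9,13-trienal | C=C(C=O)CC/C=C(\C)CC/C=C(\C)CCC=C(C)C | intermediate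
6 | (6E,10E)-7,11,15-trimethyl-3-methylidenehexadeca-6,10,14-trien-2-ol (racemic) | CC(O)C(=C)CC/C=C(\C)CC/C=C(\C)CCC=C(C)C | intermediate
7 | (6E,10E)-7,11,15-trimethyl-3-methylidenehexadeca-6,10,14-trien-2-one | CC(=O)C(=C)CC/C=C(\C)CC/C=C(\C)CCC=C(C)C | intermediate
8 | tert-butyl(dimethyl){[(6E,10E)-7,11,15-trimethyl-3-methylidenehexadeca-1,6,10,14-tetraen-2-yl]oxy}silane | C=C(O[Si](C)(C)C(C)(C)C)C(=C)CC/C=C(\C)CC/C=C(\C)CCC=C(C)C | intermediate
9 | ethyl glyoxylate | CCOC(=O)C=O | starting material
10 | ethyl (2R)-4-{[tert-butyl(dimethyl)silyl]oxy}-5-[(3E,7E)-4,8,12-trimethyltrideca-3,7,11-trien-1-yl]-3,6-dihydro-2H-pyran-2-carboxylate | CCOC(=O)[C@H]1CC(O[Si](C)(C)C(C)(C)C)=C(CC/C=C(\C)CC/C=C(\C)CCC=C(C)C)CO1 | intermediate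
11 | caesium (2R)-2-(ethoxycarbonyl)-5-[(3E,7E)-4,8,12-trimethyltrideca-3,7,11-trien-1-yl]-3,6-dihydro-2H-pyran-4-olate | CCOC(=O)[C@H]1CC([O-])=C(CC/C=C(\C)CC/C=C(\C)CCC=C(C)C)CO1.[Cs+] | intermediate (not isolated)
12 | ethyl (2R)-4-{[(trifluoromethyl)sulfonyl]oxy}-5-[(3E,7E)-4,8,12-trimethyltrideca-3,7,11-trien-1-yl]-3,6-dihydro-2H-pyran-2-carboxylate | CCOC(=O)[C@H]1CC(OS(=O)(=O)C(F)(F)F)=C(CC/C=C(\C)CC/C=C(\C)CCC=C(C)C)CO1 | intermediate
13 | ethyl (2R)-5-[(3E,7E)-4,8,12-trimethyltrideca-3,7,11-trien-1-yl]-3,6-dihydro-2H-pyran-2-carboxylate | CCOC(=O)[C@H]1CC=C(CC/C=C(\C)CC/C=C(\C)CCC=C(C)C)CO1 | intermediate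
14 | (2R)-5-[(3E,7E)-4,8,12-trimethyltrideca-3,7,11-trien-1-yl]-3,6-dihydro-2H-pyran-2-carbaldehyde | O=C[C@H]1CC=C(CC/C=C(\C)CC/C=C(\C)CCC=C(C)C)CO1 | intermediate (not isolated)
15 | (2R)-2-ethynyl-5-[(3E,7E)-4,8,12-trimethyltrideca-3,7,11-trien-1-yl]-3,6-dihydro-2H-pyran | C#C[C@H]1CC=C(CC/C=C(\C)CC/C=C(\C)CCC=C(C)C)CO1 | intermediate
16 | methyl 2-{(2R)-5-[(3E,7E)-4,8,12-trimethyltrideca-3,7,11-trien-1-yl]-3,6-dihydro-2H-pyran-2-yl}prop-2-enoate | C=C(C(=O)OC)[C@H]1CC=C(CC/C=C(\C)CC/C=C(\C)CCC=C(C)C)CO1 | intermediate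
17 | 2-{(2R)-5-[(3E,7E)-4,8,12-trimethyltrideca-3,7,11-trien-1-yl]-3,6-dihydro-2H-pyran-2-yl}prop-2-enoic acid | C=C(C(=O)O)[C@H]1CC=C(CC/C=C(\C)CC/C=C(\C)CCC=C(C)C)CO1 | target

**Step count and risks**

Total step count: 11. Longest linear sequence: 11 steps (1 and 2 to 17; 9 enters at step 6).

Steps most likely to fail:

Step 6. The glyoxylate may react by an ene pathway with the trisubstituted chain alkenes. After the C2–C3 bond forms, silyl transfer to the copper alkoxide may outrun ring closure and leave an open-chain aldol. The weakly activated diene may also be discriminated poorly by the catalyst, giving low enantiofacial selectivity. The fallback sets out from alcohol 4 and returns at ester 13, so it also bypasses steps 7 and 8; the stereocentre then comes from the chiral pool. Commercial D-allylglycine would be diazotised (NaNO2, aq. H2SO4, 0 °C → rt, retention through the α-lactone) to (2R)-2-hydroxypent-4-enoic acid F1 and esterified (EtOH, cat. H2SO4) to ethyl (2R)-2-hydroxypent-4-enoate F2. Alcohol 4 would be converted by an Appel reaction (CBr4, PPh3, CH2Cl2, 0 °C) into (5E,9E)-2-(bromomethyl)-6,10,14-trimethylpentadeca-1,5,9,13-tetraene F3. O-Alkylation of F2 with F3 (Ag2O, Et2O, rt, dark) should give ethyl (2R)-2-{[(5E,9E)-6,10,14-trimethyl-2-methylidenepentadeca-5,9,13-trien-1-yl]oxy}pent-4-enoate F4. Ring-closing metathesis (second-generation Grubbs catalyst, CH2Cl2, 40 °C, high dilution) between the vinyl group and the 1,1-disubstituted alkene should then close the six-membered ring to 13.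

Step 10. The acid co-catalyst may add methanol to, or cyclise, the polyene chain, the allylic ring ether may ionise on palladium, and the ester may be delivered to the terminal carbon. The fallback sets out from alkyne 15 and returns at ester 16 without any acid. Hydrostannation catalysed by Mo(CO)3(CNt-Bu)3 (Bu3SnH, THF, 55 °C), which places tin on the internal carbon of propargylic ethers, should give tributyl{1-[(2R)-5-[(3E,7E)-4,8,12-trimethyltrideca-3,7,11-trien-1-yl]-3,6-dihydro-2H-pyran-2-yl]ethenyl}stannane F5. Iododestannylation (I2, CH2Cl2, −78 → 0 °C) should give (2R)-2-(1-iodoethenyl)-5-[(3E,7E)-4,8,12-trimethyltrideca-3,7,11-trien-1-yl]-3,6-dihydro-2H-pyran F6. Methoxycarbonylation catalysed by Pd(PPh3)4 (CO 1 atm, MeOH, Et3N, DMF, 50 °C) should then give 16.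

Step 9. The α-alkoxy aldehyde may epimerise at C2 in alkaline methanol before it is homologated, and over-reduction to the primary alcohol may compete. The fallback sets out from ester 13 and returns at alkyne 15, and keeps the aldehyde away from protic base. Full reduction (LiAlH4, Et2O, 0 °C) gives [(2R)-5-[(3E,7E)-4,8,12-trimethyltrideca-3,7,11-trien-1-yl]-3,6-dihydro-2H-pyran-2-yl]methanol F7. Dess–Martin oxidation (NaHCO3, CH2Cl2, 0 °C) gives aldehyde 14, which is taken at once into a Corey–Fuchs sequence. CBr4 and PPh3 (CH2Cl2, 0 °C) give (2R)-2-(2,2-dibromoethenyl)-5-[(3E,7E)-4,8,12-trimethyltrideca-3,7,11-trien-1-yl]-3,6-dihydro-2H-pyran F8, and n-BuLi (2.1 equiv, THF, −78 °C; then H2O) gives 15.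

Further compounds
F1 | step 6 | (2R)-2-hydroxypent-4-enoic acid | OC(=O)[C@H](O)CC=C
F2 | step 6 | ethyl (2R)-2-hydroxypent-4-enoate | CCOC(=O)[C@H](O)CC=C
F3 | step 6 | (5E,9E)-2-(bromomethyl)-6,10,14-trimethylpentadeca-1,5,9,13-tetraene | C=C(CBr)CC/C=C(\C)CC/C=C(\C)CCC=C(C)C
F4 | step 6 | ethyl (2R)-2-{[(5E,9E)-6,10,14-trimethyl-2-methylidenepentadeca-5,9,13-trien-1-yl]oxy}pent-4-enoate | CCOC(=O)[C@H](OCC(=C)CC/C=C(\C)CC/C=C(\C)CCC=C(C)C)CC=C
F5 | step 10 | tributyl{1-[(2R)-5-[(3E,7E)-4,8,12-trimethyltrideca-3,7,11-trien-1-yl]-3,6-dihydro-2H-pyran-2-yl]ethenyl}stannane | C=C([Sn](CCCC)(CCCC)CCCC)[C@H]1CC=C(CC/C=C(\C)CC/C=C(\C)CCC=C(C)C)CO1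
F6 | step 10 | (2R)-2-(1-iodoethenyl)-5-[(3E,7E)-4,8,12-trimethyltrideca-3,7,11-trien-1-yl]-3,6-dihydro-2H-pyran | C=C(I)[C@H]1CC=C(CC/C=C(\C)CC/C=C(\C)CCC=C(C)C)CO1
F7 | step 9 | [(2R)-5-[(3E,7E)-4,8,12-trimethyltrideca-3,7,11-trien-1-yl]-3,6-dihydro-2H-pyran-2-yl]methanol | OC[C@H]1CC=C(CC/C=C(\C)CC/C=C(\C)CCC=C(C)C)CO1
F8 | step 9 | (2R)-2-(2,2-dibromoethenyl)-5-[(3E,7E)-4,8,12-trimethyltrideca-3,7,11-trien-1-yl]-3,6-dihydro-2H-pyran | BrC(Br)=C[C@H]1CC=C(CC/C=C(\C)CC/C=C(\C)CCC=C(C)C)CO1
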